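## The problem

Compound 24 is a linear procyanidin tetramer built from four (2R,3R)-epicatechin units. Unit 1 is joined through C4 to C6 of unit 2, unit 2 through C4 to C8 of unit 3, and unit 3 through C4 to C6 of unit 4. Each interflavan bond is β, which means 3,4-trans and 2,4-trans in its own ring C.

There are eleven stereocentres: C2 and C3 of every unit, and C4 of units 1, 2 and 3. Within a unit, the α-oriented C2 aryl group and C3 oxygen send a nucleophile to the β face of a C4 cation. Each C4 centre can therefore be controlled from its own ring, provided that ring already exists. Nothing relays stereochemistry from one unit to the next.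

Regiochemistry is the harder problem. Ring A of every unit is a phloroglucinol nucleus with two nucleophilic CH positions, and C8 reacts in preference to C6. Two of the three interflavan bonds (both 4→6) therefore run against the innate preference. In addition, a unit that must act first as a C4 electrophile and later as a C8 nucleophile tends to condense with itself.

The free compound carries sixteen phenolic and four secondary hydroxyl groups. Its catechols oxidise in air, its doubly benzylic C4–aryl bonds ionise in acid, and C2 epimerises in base. Protection therefore has to be uniform and must be removed under neutral conditions.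

The feature that opens a non-classical route is ring C of unit 3: O1, C2, C3 and C4 fused on the C4a–C8a edge, with C4 bonded to C6 of unit 4. This ring is the formal [4+2] adduct of an o-quinone methide (O=C8a–C4a=C4), whose methide carbon already carries unit 4, with a Z-configured two-carbon partner that brings the C2 aryl group and a latent C3 hydroxyl.

## Retrosynthesis

**Endgame, 24 from 23 from 22.** No skeletal bond is cut. All sixteen phenols are benzyl ethers. Four ring A positions carry bromine: C6 and C8 of unit 1, C8 of unit 2 and C8 of unit 4. These bromines are regiochemical caps and leave in the same hydrogenolysis that removes the benzyl groups. The one silyl ether, on O3 of unit 4, is cleaved just before (23 from 22). The forward reactions only need to be neutral.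

**22 to 21 plus 17: bond between C4 of unit 2 and C8 of unit 3.** This is the only interflavan bond that follows the innate C8 preference. It is therefore the one that can safely be left to a late cationic coupling of two dimers of equal size. The forward reaction must ionise C4 of unit 2 in 21 and nothing else, which a thiophilic silver salt acting on a benzyl sulfide can do. Capture must occur at C8 of unit 3 in 17 from the β face. Every other ring A position of 21 is capped, and C8 of unit 4 in 17 is capped.

**17 from 16, and 16 to 11 plus 14 through 15: O1–C2 and C3–C4 of unit 3.** The neighbouring cut, the bond from C4 of unit 3 to C6 of unit 4, would require a unit 3 electrophile with a free C8. Such a compound condenses with itself, and it would also have to attack a C6 position. Cutting ring C instead means the 4→6 bond is already in place when the ring is formed, and unit 3 never exists as a C4 cation.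

- The precursors are much simpler: the o-hydroxybenzhydrol 11 and the Z-alkenylboronate 14. One ring and three stereocentres are removed.
- Boron is chosen as the oxygen surrogate because a Z-enol ether would react with the opposite polarity. With boron the aryl group dictates the polarity, and the C–B bond is later oxidised with retention (17 from 16).
- The forward reaction must bond the boron-bearing carbon to C4 and the aryl-bearing carbon to O1. It must carry the Z geometry into the 2,3-cis relationship, place boron anti to unit 4, and choose one face of the methide 15 under catalyst control.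

**11 from 10, and 10 to 5 plus 8 through 9: carbinol carbon to C6 of unit 4.** The other carbinol bond would need a metalated phloroglucinol ring with three differentiated oxygens. Here the differentiation is carried by the aldehyde 8, which comes in two alkylations from 6 through 7. The nucleophile is reached by iodine–magnesium exchange at C6 of 5, which leaves the C8 bromide alone. The forward reaction must add a di-ortho-substituted arylmagnesium to a di-ortho-substituted aldehyde and then free the phenol without acid. This is the reason for the allyl ether.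

**5 from 4 from 3 from 2 from 1.** Only carbon–halogen and oxygen–protecting-group bonds are cut. Bromination of 2 takes the innate C8 position to give 3. After silylation to 4, the only open ring A position is C6, which takes iodine to give 5. The C8 bromine thus serves as a director for the iodination and as the cap needed in the coupling to 22.

**14 from 13 from 12.** The alkene C–B bond is cut, then the alkyne. A trans-hydroboration of the terminal alkyne 13 with pinacolborane gives the Z-boronate directly. The alkyne comes from aldehyde 12 by one-carbon homologation.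

**21 to 20 plus 19, both from 18, which comes from 3: bond between C4 of unit 1 and C6 of unit 2.** A 4→6 bond made by cationic coupling needs C8 of the nucleophile capped, as in 19, and both ring A positions of the electrophile capped, as in 20. Both compounds come from the common ether 18. The sulfide in 19 is inert to the hard Lewis acid that ionises the ether in 20. It remains as the latent leaving group used in the union with 17.

## Roads not taken

**Alternative 1:** The cut is the C4a–C5 bond of ring A of unit 2, with the whole ring assembled beforehand as a pyrone. The precursor is the 2-pyrone A1, which carries unit 1 on C3 and a cinnamoylmethyl chain on C6. Mg(OMe)2 would open it to a triketo ester, and Claisen closure with aromatisation would give the chalcone A2.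

- Merits: unit 1 sits on the future C6 before ring A exists, so the first 4→6 bond is regiochemically fixed. Claisen cyclisation of polyketide chains to phloroglucinols is a dependable reaction, and no chiral catalyst is needed.
- Weak points: the step makes an aromatic ring and no stereocentre. In A2 all of ring C of unit 2 is still missing. C2 and C3 must be set by reagent control, the 2,3-cis relationship secured, and C4 re-activated for the bond to unit 3. That is at least six further steps on a dimer. The two phenols that flank the acyl group differ only in their neighbour. Closing ring C through one gives the 4→6 isomer and through the other the 4→8 isomer, so the regiochemical question returns. Making A1 exposes the acid- and base-sensitive unit 1 to dianion acylation.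
- Comparison: as a reaction, the key step of this alternative is more secure than step 11. The chosen plan has to set against this that its key step delivers a complete ring C with three stereocentres, and that one oxidation then finishes the unit.

**Alternative 2:** The cuts are O1–C8a, C4–C4a and O1–C2 of unit 2. Fluoride would release an aryne from the silyl triflate A3, which carries unit 1. The carbonyl group of the enal A4 adds across the aryne. The resulting o-quinone methide closes by a 6π oxa-electrocyclisation to the flav-3-ene A5.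

- Merits: insertion of arynes into enal carbonyls to give 2H-chromenes is a known reaction class. The benzyloxy group next to the aryne directs the oxygen to C8a. The route is convergent.
- Weak points: C2 is created in a thermal electrocyclisation with no control element, since unit 1 is remote. A5 has no oxygen at C3, and C4 is not functionalised. Hydroboration of the flavene puts the hydroxyl trans to the aryl group, which is the catechin relationship, so an oxidation–reduction inversion is needed. C4 must then be re-oxidised to carry unit 3. The hexasubstituted precursor A3 is long to make, and fluoride rules out silyl ethers.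
- Comparison: this alternative also passes through an o-quinone methide, and its reaction type has precedent, which step 11 does not. The chosen plan has to set against this that it traps the methide with an external alkene: a catalyst can choose the face, the cis relationship comes from alkene geometry, and C3 and C4 arrive already functionalised.

**Alternative 3:** The cut is ring A of unit 4. Photolysis of the dihydropyranyl diazoketone A6 gives a vinylketene. This adds the siloxyalkyne A7, which sits on C4 of unit 3. Cyclobutenone opening and 6π closure (a Danheiser-type benzannulation) give the dimer A8.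

- Merits: the reaction class is known for siloxyalkynes. The bond to C6 of unit 4 is fixed by construction. No stereocentre is formed, so there is no facial problem. A8 is a protecting-group variant of 17 and would join the same endgame.
- Weak points: unit 4 can no longer be taken from epicatechin. Ring C of unit 4 must be synthesised enantioselectively as the diazoketone A6. The ynol silyl ether A7 on a flavan C4 is sensitive and takes several steps. The photolysis has to proceed in the presence of many aryl ether chromophores.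
- Comparison: at the key step this alternative is better than the chosen plan, in both precedent and the absence of a selectivity demand. The chosen plan has to set against this the short access to its partners (11 in eight steps, 14 in two) and the use of the chiral pool for unit 4.

Key step: step 11

Assumption: the sense of facial induction of TRIP on methide 15 cannot be predicted with confidence. The enantiomer of the acid used is the one that places unit 4 on the β face.

Assumption: 10 and 11 are carried as mixtures of carbinol epimers, because this carbon becomes the planar methide carbon of 15.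

## Route

Step 1
Reactants: 1 (−)-epicatechin
Product: 2 5,7,3',4'-tetra-O-benzylepicatechin
Conditions: BnBr (4.5 equiv), K2CO3, DMF, 0 °C to rt
Reagents that add atoms: benzyl bromide, BrCc1ccccc1
Why: Williamson etherification of the four phenols; the secondary 3-OH is not deprotonated by carbonate and stays free.

Step 2
Reactants: 2 5,7,3',4'-tetra-O-benzylepicatechin
Product: 3 8-bromo-5,7,3',4'-tetra-O-benzylepicatechin
Conditions: NBS (1.0 equiv), CH2Cl2, −40 °C to rt
Reagents that add atoms: N-bromosuccinimide, O=C1CCC(=O)N1Br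
Why: Electrophilic aromatic bromination; the phloroglucinol ring A reacts far faster than ring B and takes the first halogen at C8, its innately more nucleophilic position.

Step 3
Reactants: 3 8-bromo-5,7,3',4'-tetra-O-benzylepicatechin
Product: 4 8-bromo-3-O-(tert-butyldimethylsilyl)-5,7,3',4'-tetra-O-benzylepicatechin
Conditions: TBSCl, imidazole, DMF, rt
Reagents that add atoms: tert-butyldimethylsilyl chloride, CC(C)(C)[Si](C)(C)Cl
Why: Standard silylation of the secondary alcohol, needed so that the organomagnesium of step 7 is not quenched.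

Step 4
Reactants: 4 8-bromo-3-O-(tert-butyldimethylsilyl)-5,7,3',4'-tetra-O-benzylepicatechin
Product: 5 8-bromo-6-iodo-3-O-(tert-butyldimethylsilyl)-5,7,3',4'-tetra-O-benzylepicatechin
Conditions: NIS (1.1 equiv), TFA (10 mol%), MeCN/CH2Cl2, 0 °C to rt, dark
Reagents that add atoms: N-iodosuccinimide, O=C1CCC(=O)N1I
Why: Electrophilic aromatic iodination; C6 is the only open position of the triply oxygenated ring A, which remains more nucleophilic than the catechol diether ring B.

Step 5
Reactants: 6 2,4,6-trihydroxybenzaldehyde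
Product: 7 2,4-bis(benzyloxy)-6-hydroxybenzaldehyde
Conditions: BnBr (2.1 equiv), K2CO3 (2.2 equiv), DMF, 0 °C to rt
Reagents that add atoms: benzyl bromide, BrCc1ccccc1
Why: Selective Williamson etherification; once one ortho hydroxyl is alkylated, the remaining one is locked in a hydrogen bond to the formyl group and resists alkylation at room temperature.

Step 6
Reactants: 7 2,4-bis(benzyloxy)-6-hydroxybenzaldehyde
Product: 8 2-(allyloxy)-4,6-bis(benzyloxy)benzaldehyde
Conditions: allyl bromide, K2CO3, DMF, 60 °C
Reagents that add atoms: allyl bromide, C=CCBr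
Why: Williamson etherification of the chelated phenol on warming; allyl is chosen because it comes off later without acid, base or fluoride.

Step 7
Reactants: 5 8-bromo-6-iodo-3-O-(tert-butyldimethylsilyl)-5,7,3',4'-tetra-O-benzylepicatechin; 8 2-(allyloxy)-4,6-bis(benzyloxy)benzaldehyde
Product: 10 [2-(allyloxy)-4,6-bis(benzyloxy)phenyl][8-bromo-3-O-(tert-butyldimethylsilyl)-5,7,3',4'-tetra-O-benzylepicatechin-6-yl]methanol as a mixture of carbinol epimers, via arylmagnesium chloride 9 (not isolated)
Conditions: i-PrMgCl·LiCl (1.05 equiv), THF, −30 °C; then 8, −30 °C to rt; aq NH4Cl; Et3N-washed silica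
Reagents that add atoms: none
Why: Iodine–magnesium exchange is much faster at the C–I bond than at the C–Br bond, and the two flanking benzyloxy groups stabilise the arylmagnesium; Grignard addition to the aldehyde then gives the benzhydrol, whose configuration is irrelevant.

Step 8
Reactants: 10 [2-(allyloxy)-4,6-bis(benzyloxy)phenyl][8-bromo-3-O-(tert-butyldimethylsilyl)-5,7,3',4'-tetra-O-benzylepicatechin-6-yl]methanol
Product: 11 [4,6-bis(benzyloxy)-2-hydroxyphenyl][8-bromo-3-O-(tert-butyldimethylsilyl)-5,7,3',4'-tetra-O-benzylepicatechin-6-yl]methanol as a mixture of carbinol epimers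
Conditions: Pd(PPh3)4 (5 mol%), morpholine (5 equiv), THF, rt
Reagents that add atoms: none
Why: Tsuji–Trost deallylation; the zerovalent palladium complex ionises the aryl allyl ether and morpholine captures the allyl group, under neutral conditions that leave the acid-labile benzhydrol, the silyl ether and the hindered aryl bromide untouched.

Step 9
Reactants: 12 3,4-bis(benzyloxy)benzaldehyde
Product: 13 1,2-bis(benzyloxy)-4-ethynylbenzene
Conditions: dimethyl (1-diazo-2-oxopropyl)phosphonate, K2CO3, MeOH/THF, 0 °C to rt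
Reagents that add atoms: dimethyl (1-diazo-2-oxopropyl)phosphonate, CC(=O)C(=[N+]=[N-])P(=O)(OC)OC
Why: Seyferth–Gilbert homologation in the Ohira–Bestmann form; the diazoalkene loses nitrogen and the alkylidene carbene rearranges to the terminal alkyne.

Step 10
Reactants: 13 1,2-bis(benzyloxy)-4-ethynylbenzene
Product: 14 (Z)-2-[3,4-bis(benzyloxy)phenyl]ethenylboronic acid pinacol ester
Conditions: pinacolborane, [Rh(cod)Cl]2 (1.5 mol%), P(i-Pr)3 (6 mol%), Et3N, cyclohexane, rt; 13 in slight excess
Reagents that add atoms: pinacolborane, CC1(C)OBOC1(C)C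
Why: Rhodium-catalysed trans-hydroboration of a terminal alkyne; the reaction runs through a rhodium vinylidene, so boron and the migrated hydrogen end up trans and the Z-alkenylboronate results.

Step 11
Reactants: 11 [4,6-bis(benzyloxy)-2-hydroxyphenyl][8-bromo-3-O-(tert-butyldimethylsilyl)-5,7,3',4'-tetra-O-benzylepicatechin-6-yl]methanol; 14 (Z)-2-[3,4-bis(benzyloxy)phenyl]ethenylboronic acid pinacol ester
Product: 16 3-deoxy-3α-(4,4,5,5-tetramethyl-1,3,2-dioxaborolan-2-yl)-5,7,3',4'-tetra-O-benzylepicatechin-(4β→6)-8-bromo-3-O-(tert-butyldimethylsilyl)-5,7,3',4'-tetra-O-benzylepicatechin, via o-quinone methide 15 (not isolated)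
Conditions: 14 (2 equiv), TRIP [3,3'-bis(2,4,6-triisopropylphenyl)-1,1'-binaphthyl-2,2'-diyl hydrogen phosphate] (10 mol%, as whichever enantiomer delivers 16), 4 Å MS, toluene, 0 °C to rt, slow addition of 11
Reagents that add atoms: none
Why: Proposed new method: the chiral phosphoric acid dehydrates 11 to the hydrogen-bonded o-quinone methide 15, whose heterodiene O=C8a–C4a=C4 adds the aryl-polarised Z-alkene 14 in an asynchronous inverse-demand oxa-Diels–Alder reaction, the boron-bearing carbon bonding to the methide carbon C4 and the aryl-bearing carbon to O1; the closest known reaction type is the phosphoric-acid-catalysed [4+2] of o-quinone methides from o-hydroxybenzhydrols with styrenes, enol ethers and enamides. Ring C of unit 3 closes as a six-membered ring by [4+2] cycloaddition, with O1–C2 and C3–C4 formed in one event. C4 is set by the catalyst, which shields one face of the bound methide, because unit 4 is locally symmetric at C6 and its own stereocentres are too remote to choose a face. C3 is set relative to C4 by the approach that keeps the pinacolboryl group anti to the di-ortho-substituted aryl group on C4 (endo to the Z-methide that the peri 5-benzyloxy group favours), which gives 3,4-trans. C2 is set relative to C3 by suprafacial addition to the Z-alkene, which gives 2,3-cis. Regioselectivity is secured by the 4-benzyloxyphenyl donor, which makes the boron-bearing carbon the nucleophilic terminus and places the developing positive charge at the benzylic carbon, β to boron. Retention of alkene geometry is supported by a weak acid in a non-polar solvent, so that ring closure outruns bond rotation in any zwitterion. The wrong-face adduct is a diastereomer, because unit 4 is enantiopure, and is removed by chromatography.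

Step 12
Reactants: 16 3-deoxy-3α-(pinacolboryl) dimer
Product: 17 5,7,3',4'-tetra-O-benzylepicatechin-(4β→6)-8-bromo-3-O-(tert-butyldimethylsilyl)-5,7,3',4'-tetra-O-benzylepicatechin
Conditions: NaBO3·4H2O (5 equiv), THF/H2O, rt
Reagents that add atoms: sodium perborate, [Na+].[Na+].O[B-]1(O)OO[B-](O)(O)OO1
Why: Oxidation of a secondary alkyl pinacolboronate by 1,2-migration from boron to oxygen with retention, so the 3α-boryl group becomes the 3α-hydroxyl of an epicatechin unit; the axial C–B bond is not antiperiplanar to C2–O1, which disfavours ring-opening elimination.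

Step 13
Reactants: 3 8-bromo-5,7,3',4'-tetra-O-benzylepicatechin
Product: 18 8-bromo-4β-(2-ethoxyethoxy)-5,7,3',4'-tetra-O-benzylepicatechin
Conditions: DDQ (2 equiv), 2-ethoxyethanol (10 equiv), CH2Cl2, rt
Reagents that add atoms: 2-ethoxyethanol, CCOCCO
Why: DDQ abstracts hydride from the benzylic C4 of the electron-rich ring, and the alcohol captures the cation from the β face, anti to the 2-aryl and 3-hydroxyl groups.

Step 14
Reactants: 18 8-bromo-4β-(2-ethoxyethoxy)-5,7,3',4'-tetra-O-benzylepicatechin
Product: 19 8-bromo-4β-(benzylsulfanyl)-5,7,3',4'-tetra-O-benzylepicatechin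
Conditions: BnSH (3 equiv), BF3·OEt2 (1.2 equiv), CH2Cl2, −78 to −20 °C
Reagents that add atoms: phenylmethanethiol, SCc1ccccc1
Why: Lewis-acid ionisation of the C4 ether and capture of the cation by the thiol from the β face; the excess thiol outcompetes the weakly nucleophilic C6 of a second molecule.

Step 15
Reactants: 18 8-bromo-4β-(2-ethoxyethoxy)-5,7,3',4'-tetra-O-benzylepicatechin
Product: 20 6,8-dibromo-4β-(2-ethoxyethoxy)-5,7,3',4'-tetra-O-benzylepicatechin
Conditions: NBS (1.1 equiv), CH2Cl2, −20 °C to rt
Reagents that add atoms: N-bromosuccinimide, O=C1CCC(=O)N1Br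
Why: Electrophilic bromination of the last open ring A position, giving an electrophile that cannot condense with itself.

Step 16
Reactants: 20 6,8-dibromo-4β-(2-ethoxyethoxy)-5,7,3',4'-tetra-O-benzylepicatechin; 19 8-bromo-4β-(benzylsulfanyl)-5,7,3',4'-tetra-O-benzylepicatechin
Product: 21 6,8-dibromo-5,7,3',4'-tetra-O-benzylepicatechin-(4β→6)-8-bromo-4β-(benzylsulfanyl)-5,7,3',4'-tetra-O-benzylepicatechin
Conditions: 19 (1.5 equiv), BF3·OEt2 (1.5 equiv), 4 Å MS, CH2Cl2, −78 to −30 °C
Reagents that add atoms: none
Why: Friedel–Crafts-type flavanyl cation coupling; the hard Lewis acid ionises the C4 ether of 20 but not the sulfide of 19, whose C8 bromine leaves C6 as the only site of attack, and the cation is taken from the β face to give the 3,4-trans bond.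

Step 17
Reactants: 21 upper dimer sulfide; 17 lower dimer
Product: 22 6,8-dibromo-5,7,3',4'-tetra-O-benzylepicatechin-(4β→6)-8-bromo-5,7,3',4'-tetra-O-benzylepicatechin-(4β→8)-5,7,3',4'-tetra-O-benzylepicatechin-(4β→6)-8-bromo-3-O-(tert-butyldimethylsilyl)-5,7,3',4'-tetra-O-benzylepicatechin
Conditions: 17 (1.2 equiv), AgBF4 (2.5 equiv), 2,6-di-tert-butyl-4-methylpyridine, THF/CH2Cl2, −20 to 0 °C, dark
Reagents that add atoms: none
Why: Thiophilic silver activation of the flavan-4-yl benzyl sulfide gives the C4 cation of unit 2 under near-neutral conditions; C8 of unit 3 is the most nucleophilic uncapped position in 17 and attacks from the β face, anti to the 2-aryl and 3-hydroxyl groups of unit 2.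

Step 18
Reactants: 22 protected tetramer silyl ether
Product: 23 the same tetramer with free 3-OH on unit 4
Conditions: TBAF (3 equiv), AcOH (3 equiv), THF, 0 °C to rt
Reagents that add atoms: none
Why: Fluoride cleavage of the secondary silyl ether; the acetic acid buffer keeps the medium from becoming basic enough to epimerise C2.

Step 19
Reactants: 23 hexadeca-O-benzyl tetrabromo tetramer
Product: 24 epicatechin-(4β→6)-epicatechin-(4β→8)-epicatechin-(4β→6)-epicatechin
Conditions: H2 (1 atm), Pd(OH)2/C, NaOAc, THF/MeOH/H2O, rt; filtration under argon, lyophilisation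
Reagents that add atoms: none
Why: Hydrogenolysis removes the sixteen benzyl ethers and the four aryl bromides in one neutral operation; acetate buffers the hydrogen bromide so that the interflavan bonds are not exposed to strong acid.

## Compound list

1 | (−)-epicatechin, (2R,3R)-2-(3,4-dihydroxyphenyl)chroman-3,5,7-triol | O[C@@H]1Cc2c(O)cc(O)cc2O[C@@H]1c1ccc(O)c(O)c1 | starting material
2 | 5,7,3',4'-tetra-O-benzylepicatechin | O[C@@H]1Cc2c(OCc3ccccc3)cc(OCc3ccccc3)cc2O[C@@H]1c4ccc(OCc3ccccc3)c(OCc3ccccc3)c4 | intermediate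
3 | 8-bromo-5,7,3',4'-tetra-O-benzylepicatechin | O[C@@H]1Cc2c(OCc3ccccc3)cc(OCc3ccccc3)c(Br)c2O[C@@H]1c4ccc(OCc3ccccc3)c(OCc3ccccc3)c4 | intermediate
4 | 8-bromo-3-O-(tert-butyldimethylsilyl)-5,7,3',4'-tetra-O-benzylepicatechin | CC(C)(C)[Si](C)(C)O[C@@H]1Cc2c(OCc3ccccc3)cc(OCc3ccccc3)c(Br)c2O[C@@H]1c4ccc(OCc3ccccc3)c(OCc3ccccc3)c4 | intermediate
5 | 8-bromo-6-iodo-3-O-(tert-butyldimethylsilyl)-5,7,3',4'-tetra-O-benzylepicatechin | CC(C)(C)[Si](C)(C)O[C@@H]1Cc2c(OCc3ccccc3)c(I)c(OCc3ccccc3)c(Br)c2O[C@@H]1c4ccc(OCc3ccccc3)c(OCc3ccccc3)c4 | intermediate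
6 | 2,4,6-trihydroxybenzaldehyde | O=Cc1c(O)cc(O)cc1O | starting material
7 | 2,4-bis(benzyloxy)-6-hydroxybenzaldehyde | O=Cc1c(O)cc(OCc3ccccc3)cc1OCc3ccccc3 | intermediate
8 | 2-(allyloxy)-4,6-bis(benzyloxy)benzaldehyde | O=Cc1c(OCC=C)cc(OCc3ccccc3)cc1OCc3ccccc3 | intermediate
9 | C6 arylmagnesium chloride of unit 4 (LiCl complex; 8-bromo, 3-O-TBS, tetra-O-benzyl) | CC(C)(C)[Si](C)(C)O[C@@H]1Cc2c(OCc3ccccc3)c([Mg]Cl)c(OCc3ccccc3)c(Br)c2O[C@@H]1c4ccc(OCc3ccccc3)c(OCc3ccccc3)c4 | intermediate (not isolated)
10 | [2-(allyloxy)-4,6-bis(benzyloxy)phenyl][8-bromo-3-O-(tert-butyldimethylsilyl)-5,7,3',4'-tetra-O-benzylepicatechin-6-yl]methanol, both carbinol epimers | C=CCOc1cc(OCc3ccccc3)cc(OCc3ccccc3)c1C(O)c5c(OCc3ccccc3)c(Br)c6c(c5OCc3ccccc3)C[C@@H](O[Si](C)(C)C(C)(C)C)[C@@H](c4ccc(OCc3ccccc3)c(OCc3ccccc3)c4)O6 | intermediate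
11 | [4,6-bis(benzyloxy)-2-hydroxyphenyl][8-bromo-3-O-(tert-butyldimethylsilyl)-5,7,3',4'-tetra-O-benzylepicatechin-6-yl]methanol, both carbinol epimers | Oc1cc(OCc3ccccc3)cc(OCc3ccccc3)c1C(O)c5c(OCc3ccccc3)c(Br)c6c(c5OCc3ccccc3)C[C@@H](O[Si](C)(C)C(C)(C)C)[C@@H](c4ccc(OCc3ccccc3)c(OCc3ccccc3)c4)O6 | intermediate
12 | 3,4-bis(benzyloxy)benzaldehyde | O=Cc1ccc(OCc3ccccc3)c(OCc3ccccc3)c1 | starting material
13 | 1,2-bis(benzyloxy)-4-ethynylbenzene | C#Cc1ccc(OCc3ccccc3)c(OCc3ccccc3)c1 | intermediate
14 | (Z)-2-[3,4-bis(benzyloxy)phenyl]ethenylboronic acid pinacol ester | CC1(C)OB(OC1(C)C)/C=C\c2ccc(OCc3ccccc3)c(OCc3ccccc3)c2 | intermediate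
15 | 3,5-bis(benzyloxy)-6-[(unit 4-6-yl)methylidene]cyclohexa-2,4-dien-1-one, drawn as the Z isomer (aryl syn to the carbonyl) | O=C1C=C(OCc3ccccc3)C=C(OCc3ccccc3)/C1=C/c5c(OCc3ccccc3)c(Br)c6c(c5OCc3ccccc3)C[C@@H](O[Si](C)(C)C(C)(C)C)[C@@H](c4ccc(OCc3ccccc3)c(OCc3ccccc3)c4)O6 | intermediate (not isolated)
16 | 3-deoxy-3α-(pinacolboryl)-5,7,3',4'-tetra-O-benzylepicatechin-(4β→6)-8-bromo-3-O-(tert-butyldimethylsilyl)-5,7,3',4'-tetra-O-benzylepicatechin (2,3-cis, 3,4-trans in unit 3) | O(Cc3ccccc3)c1cc(OCc3ccccc3)c2c(c1)O[C@H](c4ccc(OCc3ccccc3)c(OCc3ccccc3)c4)[C@H](B7OC(C)(C)C(C)(C)O7)[C@H]2c5c(OCc3ccccc3)c(Br)c6c(c5OCc3ccccc3)C[C@@H](O[Si](C)(C)C(C)(C)C)[C@@H](c4ccc(OCc3ccccc3)c(OCc3ccccc3)c4)O6 | intermediate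
17 | 5,7,3',4'-tetra-O-benzylepicatechin-(4β→6)-8-bromo-3-O-(tert-butyldimethylsilyl)-5,7,3',4'-tetra-O-benzylepicatechin | O(Cc3ccccc3)c1cc(OCc3ccccc3)c2c(c1)O[C@H](c4ccc(OCc3ccccc3)c(OCc3ccccc3)c4)[C@H](O)[C@H]2c5c(OCc3ccccc3)c(Br)c6c(c5OCc3ccccc3)C[C@@H](O[Si](C)(C)C(C)(C)C)[C@@H](c4ccc(OCc3ccccc3)c(OCc3ccccc3)c4)O6 | intermediate
18 | 8-bromo-4β-(2-ethoxyethoxy)-5,7,3',4'-tetra-O-benzylepicatechin | Brc1c(OCc3ccccc3)cc(OCc3ccccc3)c2c1O[C@H](c4ccc(OCc3ccccc3)c(OCc3ccccc3)c4)[C@H](O)[C@H]2OCCOCC | intermediate
19 | 8-bromo-4β-(benzylsulfanyl)-5,7,3',4'-tetra-O-benzylepicatechin | Brc1c(OCc3ccccc3)cc(OCc3ccccc3)c2c1O[C@H](c4ccc(OCc3ccccc3)c(OCc3ccccc3)c4)[C@H](O)[C@H]2SCc3ccccc3 | intermediate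
20 | 6,8-dibromo-4β-(2-ethoxyethoxy)-5,7,3',4'-tetra-O-benzylepicatechin | Brc1c(OCc3ccccc3)c(Br)c(OCc3ccccc3)c2c1O[C@H](c4ccc(OCc3ccccc3)c(OCc3ccccc3)c4)[C@H](O)[C@H]2OCCOCC | intermediate
21 | 6,8-dibromo-5,7,3',4'-tetra-O-benzylepicatechin-(4β→6)-8-bromo-4β-(benzylsulfanyl)-5,7,3',4'-tetra-O-benzylepicatechin | Brc1c(OCc3ccccc3)c(Br)c(OCc3ccccc3)c2c1O[C@H](c4ccc(OCc3ccccc3)c(OCc3ccccc3)c4)[C@H](O)[C@H]2c5c(OCc3ccccc3)c(Br)c6c(c5OCc3ccccc3)[C@H](SCc3ccccc3)[C@@H](O)[C@@H](c4ccc(OCc3ccccc3)c(OCc3ccccc3)c4)O6 | intermediate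
22 | protected tetramer: units 1 to 4 as tetra-O-benzyl ethers, 6,8-dibromo on unit 1, 8-bromo on units 2 and 4, 3-O-TBS on unit 4, linkages 4β→6, 4β→8, 4β→6 | Brc1c(OCc3ccccc3)c(Br)c(OCc3ccccc3)c2c1O[C@H](c4ccc(OCc3ccccc3)c(OCc3ccccc3)c4)[C@H](O)[C@H]2c5c(OCc3ccccc3)c(Br)c6c(c5OCc3ccccc3)[C@H](c7c(OCc3ccccc3)cc(OCc3ccccc3)c8c7O[C@H](c4ccc(OCc3ccccc3)c(OCc3ccccc3)c4)[C@H](O)[C@H]8c1c(OCc3ccccc3)c(Br)c2c(c1OCc3ccccc3)C[C@@H](O[Si](C)(C)C(C)(C)C)[C@@H](c4ccc(OCc3ccccc3)c(OCc3ccccc3)c4)O2)[C@@H](O)[C@@H](c4ccc(OCc3ccccc3)c(OCc3ccccc3)c4)O6 | intermediate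
23 | protected tetramer as 22 with free 3-OH on unit 4 | Brc1c(OCc3ccccc3)c(Br)c(OCc3ccccc3)c2c1O[C@H](c4ccc(OCc3ccccc3)c(OCc3ccccc3)c4)[C@H](O)[C@H]2c5c(OCc3ccccc3)c(Br)c6c(c5OCc3ccccc3)[C@H](c7c(OCc3ccccc3)cc(OCc3ccccc3)c8c7O[C@H](c4ccc(OCc3ccccc3)c(OCc3ccccc3)c4)[C@H](O)[C@H]8c1c(OCc3ccccc3)c(Br)c2c(c1OCc3ccccc3)C[C@@H](O)[C@@H](c4ccc(OCc3ccccc3)c(OCc3ccccc3)c4)O2)[C@@H](O)[C@@H](c4ccc(OCc3ccccc3)c(OCc3ccccc3)c4)O6 | intermediate
24 | epicatechin-(4β→6)-epicatechin-(4β→8)-epicatechin-(4β→6)-epicatechin (CNP0120618.1) | Oc1cc(O)c2c(c1)O[C@H](c1ccc(O)c(O)c1)[C@H](O)[C@H]2c1c(O)cc2c(c1O)[C@H](c1c(O)cc(O)c3c1O[C@H](c1ccc(O)c(O)c1)[C@H](O)[C@H]3c1c(O)cc3c(c1O)C[C@@H](O)[C@@H](c1ccc(O)c(O)c1)O3)[C@@H](O)[C@@H](c1ccc(O)c(O)c1)O2 | target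

## Step count and least certain steps

Total step count: 19. Longest linear sequence: 11 steps (steps 1, 2, 3, 4, 7, 8, 11, 12, 17, 18, 19).

**Step 11 (key step, proposed new method).** Several things can go wrong.
- The addition may become stepwise, so that bond rotation in the benzylic zwitterion erodes the 2,3-cis relationship.
- The β-boryl cation may lose boron, giving open-chain alkenylation in place of ring closure.
- Facial selectivity may be poor, because the catalyst pocket has to accommodate a very hindered methide.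
- The methide may condense with the phloroglucinol ring of unreacted 11.

The fallback gives up the cycloaddition and takes ring C of unit 3 from epicatechin. It sets out from 2, 21 and 4 and rejoins the route at 22. Compound 2 is oxidised with DDQ in the presence of 2-ethoxyethanol to 4β-(2-ethoxyethoxy)-5,7,3',4'-tetra-O-benzylepicatechin F1. The sulfide 21 is activated with AgBF4 and 2,6-di-tert-butyl-4-methylpyridine and captured by C8 of F1. This gives the trimer 6,8-dibromo-tetra-O-benzylepicatechin-(4β→6)-8-bromo-tetra-O-benzylepicatechin-(4β→8)-4β-(2-ethoxyethoxy)-tetra-O-benzylepicatechin F2, whose ether survives the soft activation. BF3·OEt2 then ionises that ether in the presence of an excess of the bromide 4, whose only open position is C6, and this gives 22. Unit 3 thus acts as a nucleophile first and as an electrophile only after its C8 is substituted, which avoids self-condensation.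

**Step 17.** Ionisation and capture between two hindered dimers may be slow. Attack may compete at C6 of unit 3. The silyl ether may be lost to adventitious HBF4.

The fallback grows the chain one unit at a time. It sets out from 17, 18 and 20 and rejoins at 24.
- BF3·OEt2 ionises 18 in the presence of 17 and gives the trimer 8-bromo-tetra-O-benzylepicatechin-(4β→8)-tetra-O-benzylepicatechin-(4β→6)-8-bromo-3-O-TBS-tetra-O-benzylepicatechin F3.
- NBS then brominates C6 of unit 3, the only ring A without a bromine, and gives the capped trimer F4.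
- The fully capped electrophile 20 with BF3·OEt2 can now only reach C6 of the first unit of F4 (unit 2 of the target). This gives the pentabromo tetramer F5.
- TBAF with AcOH gives the desilylated pentabromo tetramer F6, and hydrogenolysis under the conditions of step 19 gives 24.

**Step 7.** Addition of the di-ortho-substituted arylmagnesium to the di-ortho-substituted aldehyde may be sluggish. The result would be protonation of 9, or bromine–magnesium exchange on warming.

The fallback reverses the polarity. It sets out from 5 and rejoins at 11. The arylmagnesium 9 is quenched with DMF to 8-bromo-3-O-(tert-butyldimethylsilyl)-5,7,3',4'-tetra-O-benzylepicatechin-6-carbaldehyde F7. The bromomagnesium phenoxide of commercial 3,5-bis(benzyloxy)phenol (EtMgBr, toluene) then adds through its ortho carbon to F7. This is the ortho-specific hydroxyalkylation of a magnesium phenoxide, and it gives 11 directly without 8 and 10.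

**Step 10.** Conventional syn hydroboration, or isomerisation by rhodium hydride, may erode the Z selectivity for this electron-rich aryl alkyne.

The fallback sets out from 13 and rejoins at 14. Deprotonation with n-BuLi and borylation with 2-isopropoxy-4,4,5,5-tetramethyl-1,3,2-dioxaborolane give 2-{[3,4-bis(benzyloxy)phenyl]ethynyl}-4,4,5,5-tetramethyl-1,3,2-dioxaborolane F8. Syn hydrozirconation with Cp2Zr(H)Cl and protonolysis of the C–Zr bond with water then fix the Z geometry.

## Further compounds

F1 | step 11 | 4β-(2-ethoxyethoxy)-5,7,3',4'-tetra-O-benzylepicatechin | O(Cc3ccccc3)c1cc(OCc3ccccc3)c2c(c1)O[C@H](c4ccc(OCc3ccccc3)c(OCc3ccccc3)c4)[C@H](O)[C@H]2OCCOCC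
F2 | step 11 | 6,8-dibromo-tetra-O-benzylepicatechin-(4β→6)-8-bromo-tetra-O-benzylepicatechin-(4β→8)-4β-(2-ethoxyethoxy)-tetra-O-benzylepicatechin | Brc1c(OCc3ccccc3)c(Br)c(OCc3ccccc3)c2c1O[C@H](c4ccc(OCc3ccccc3)c(OCc3ccccc3)c4)[C@H](O)[C@H]2c5c(OCc3ccccc3)c(Br)c6c(c5OCc3ccccc3)[C@H](c7c(OCc3ccccc3)cc(OCc3ccccc3)c8c7O[C@H](c4ccc(OCc3ccccc3)c(OCc3ccccc3)c4)[C@H](O)[C@H]8OCCOCC)[C@@H](O)[C@@H](c4ccc(OCc3ccccc3)c(OCc3ccccc3)c4)O6
F3 | step 17 | 8-bromo-tetra-O-benzylepicatechin-(4β→8)-tetra-O-benzylepicatechin-(4β→6)-8-bromo-3-O-TBS-tetra-O-benzylepicatechin | Brc1c(OCc3ccccc3)cc(OCc3ccccc3)c2c1O[C@H](c4ccc(OCc3ccccc3)c(OCc3ccccc3)c4)[C@H](O)[C@H]2c7c(OCc3ccccc3)cc(OCc3ccccc3)c8c7O[C@H](c4ccc(OCc3ccccc3)c(OCc3ccccc3)c4)[C@H](O)[C@H]8c5c(OCc3ccccc3)c(Br)c6c(c5OCc3ccccc3)C[C@@H](O[Si](C)(C)C(C)(C)C)[C@@H](c4ccc(OCc3ccccc3)c(OCc3ccccc3)c4)O6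
F4 | step 17 | trimer F3 with bromine at C6 of its middle unit | Brc1c(OCc3ccccc3)cc(OCc3ccccc3)c2c1O[C@H](c4ccc(OCc3ccccc3)c(OCc3ccccc3)c4)[C@H](O)[C@H]2c7c(OCc3ccccc3)c(Br)c(OCc3ccccc3)c8c7O[C@H](c4ccc(OCc3ccccc3)c(OCc3ccccc3)c4)[C@H](O)[C@H]8c5c(OCc3ccccc3)c(Br)c6c(c5OCc3ccccc3)C[C@@H](O[Si](C)(C)C(C)(C)C)[C@@H](c4ccc(OCc3ccccc3)c(OCc3ccccc3)c4)O6
F5 | step 17 | pentabromo tetramer: as 22 with an additional bromine at C6 of unit 3 | Brc1c(OCc3ccccc3)c(Br)c(OCc3ccccc3)c2c1O[C@H](c4ccc(OCc3ccccc3)c(OCc3ccccc3)c4)[C@H](O)[C@H]2c5c(OCc3ccccc3)c(Br)c6c(c5OCc3ccccc3)[C@H](c7c(OCc3ccccc3)c(Br)c(OCc3ccccc3)c8c7O[C@H](c4ccc(OCc3ccccc3)c(OCc3ccccc3)c4)[C@H](O)[C@H]8c1c(OCc3ccccc3)c(Br)c2c(c1OCc3ccccc3)C[C@@H](O[Si](C)(C)C(C)(C)C)[C@@H](c4ccc(OCc3ccccc3)c(OCc3ccccc3)c4)O2)[C@@H](O)[C@@H](c4ccc(OCc3ccccc3)c(OCc3ccccc3)c4)O6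
F6 | step 17 | desilylated pentabromo tetramer: as 23 with an additional bromine at C6 of unit 3 | Brc1c(OCc3ccccc3)c(Br)c(OCc3ccccc3)c2c1O[C@H](c4ccc(OCc3ccccc3)c(OCc3ccccc3)c4)[C@H](O)[C@H]2c5c(OCc3ccccc3)c(Br)c6c(c5OCc3ccccc3)[C@H](c7c(OCc3ccccc3)c(Br)c(OCc3ccccc3)c8c7O[C@H](c4ccc(OCc3ccccc3)c(OCc3ccccc3)c4)[C@H](O)[C@H]8c1c(OCc3ccccc3)c(Br)c2c(c1OCc3ccccc3)C[C@@H](O)[C@@H](c4ccc(OCc3ccccc3)c(OCc3ccccc3)c4)O2)[C@@H](O)[C@@H](c4ccc(OCc3ccccc3)c(OCc3ccccc3)c4)O6
F7 | step 7 | 8-bromo-3-O-(tert-butyldimethylsilyl)-5,7,3',4'-tetra-O-benzylepicatechin-6-carbaldehyde | O=Cc5c(OCc3ccccc3)c(Br)c6c(c5OCc3ccccc3)C[C@@H](O[Si](C)(C)C(C)(C)C)[C@@H](c4ccc(OCc3ccccc3)c(OCc3ccccc3)c4)O6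
F8 | step 10 | 2-{[3,4-bis(benzyloxy)phenyl]ethynyl}-4,4,5,5-tetramethyl-1,3,2-dioxaborolane | CC1(C)OB(OC1(C)C)C#Cc2ccc(OCc3ccccc3)c(OCc3ccccc3)c2
A1 | alternative 1 | 4-(benzyloxy)-6-{(E)-4-[3,4-bis(benzyloxy)phenyl]-2-oxobut-3-en-1-yl}-3-(3-O-TBS-5,7,3',4'-tetra-O-benzylepicatechin-4β-yl)-2H-pyran-2-one | O(Cc3ccccc3)c1cc(OCc3ccccc3)c2c(c1)O[C@H](c4ccc(OCc3ccccc3)c(OCc3ccccc3)c4)[C@H](O[Si](C)(C)C(C)(C)C)[C@H]2C5=C(OCc3ccccc3)C=C(CC(=O)/C=C/c4ccc(OCc3ccccc3)c(OCc3ccccc3)c4)OC5=O
A2 | alternative 1 | (E)-chalcone of unit 2: 4'-benzyloxy-2',6'-dihydroxy-3'-(3-O-TBS-5,7,3',4'-tetra-O-benzylepicatechin-4β-yl)-3,4-bis(benzyloxy)chalcone | O(Cc3ccccc3)c1cc(OCc3ccccc3)c2c(c1)O[C@H](c4ccc(OCc3ccccc3)c(OCc3ccccc3)c4)[C@H](O[Si](C)(C)C(C)(C)C)[C@H]2c5c(OCc3ccccc3)cc(O)c(C(=O)/C=C/c4ccc(OCc3ccccc3)c(OCc3ccccc3)c4)c5O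
A3 | alternative 2 | 3,5-bis(benzyloxy)-4-(3,5,7,3',4'-penta-O-benzylepicatechin-4β-yl)-2-(trimethylsilyl)phenyl trifluoromethanesulfonate | O(Cc3ccccc3)c1cc(OCc3ccccc3)c2c(c1)O[C@H](c4ccc(OCc3ccccc3)c(OCc3ccccc3)c4)[C@H](OCc3ccccc3)[C@H]2c5c(OCc3ccccc3)cc(OS(=O)(=O)C(F)(F)F)c([Si](C)(C)C)c5OCc3ccccc3
A4 | alternative 2 | (E)-3-[3,4-bis(benzyloxy)phenyl]prop-2-enal | O=C/C=C/c1ccc(OCc3ccccc3)c(OCc3ccccc3)c1
A5 | alternative 2 | 3,5,7,3',4'-penta-O-benzylepicatechin-(4β→6)-(2S)-5,7,3',4'-tetra-O-benzylflav-3-ene | O(Cc3ccccc3)c1cc(OCc3ccccc3)c2c(c1)O[C@H](c4ccc(OCc3ccccc3)c(OCc3ccccc3)c4)[C@H](OCc3ccccc3)[C@H]2c5c(OCc3ccccc3)cc6c(c5OCc3ccccc3)C=C[C@@H](c4ccc(OCc3ccccc3)c(OCc3ccccc3)c4)O6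
A6 | alternative 3 | 1-{2-[3,4-bis(benzyloxy)phenyl]-3-(tert-butyldimethylsilyloxy)-3,4-dihydro-2H-pyran-6-yl}-2-diazoethanone with the C2 and C3 configurations of unit 4 | [N-]=[N+]=CC(=O)C1=CC[C@@H](O[Si](C)(C)C(C)(C)C)[C@@H](c4ccc(OCc3ccccc3)c(OCc3ccccc3)c4)O1
A7 | alternative 3 | 4β-[(triisopropylsilyloxy)ethynyl]-3-O-TBS-5,7,3',4'-tetra-O-benzylepicatechin | O(Cc3ccccc3)c1cc(OCc3ccccc3)c2c(c1)O[C@H](c4ccc(OCc3ccccc3)c(OCc3ccccc3)c4)[C@H](O[Si](C)(C)C(C)(C)C)[C@H]2C#CO[Si](C(C)C)(C(C)C)C(C)C
A8 | alternative 3 | 3-O-TBS-5,7,3',4'-tetra-O-benzylepicatechin-(4β→6)-3-O-TBS-7-O-triisopropylsilyl-3',4'-di-O-benzylepicatechin with free 5-OH | O(Cc3ccccc3)c1cc(OCc3ccccc3)c2c(c1)O[C@H](c4ccc(OCc3ccccc3)c(OCc3ccccc3)c4)[C@H](O[Si](C)(C)C(C)(C)C)[C@H]2c5c(O[Si](C(C)C)(C(C)C)C(C)C)cc6c(c5O)C[C@@H](O[Si](C)(C)C(C)(C)C)[C@@H](c4ccc(OCc3ccccc3)c(OCc3ccccc3)c4)O6
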